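**Assumptions (one line):** The Z-alkene is kept throughout. L-Threitol acetonide, 8-bromooctan-1-ol and nonyltriphenylphosphonium bromide are treated as commercial.

**Retrosynthesis**
1. Pleiogenone A (16) comes from acid hydrolysis of the 4,5-acetonide of cyclohexenone 15.
2. The only ring bond formed is C1–C6. It is made by a proposed NHC-catalysed intramolecular crossed benzoin of the (Z)-enal/α-alkoxy-ketone 14. This closes the ring, forms the enone and sets the tertiary carbinol C6.
3. Ketone 14 comes from Grignard addition of (Z)-heptadec-8-enyl-MgBr to an aldehyde derived from L-threitol acetonide, followed by oxidation. The Z-enal comes from Still–Gennari olefination, DIBAL reduction and oxidation.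
4. C4 and C5 (trans-diol) come from L-threitol (chiral pool). The C17 chain comes from 8-bromooctanal plus a Z-selective Wittig reaction.

---

**Step 1**
Reactants: 1 (2,3-O-isopropylidene-L-threitol)
Product: 2 (1-O-TBS-2,3-O-isopropylidene-L-threitol)
Conditions: NaH (1.0 equiv), THF, 0 °C, then TBSCl, 0 °C → rt
Reagents that add atoms: TBSCl, CC(C)(C)[Si](C)(C)Cl
Why: Statistical mono-silylation of a C2-symmetric diol (Williamson-type silylation of the mono-alkoxide) differentiates the two ends and keeps both threitol stereocenters.

**Step 2**
Reactants: 2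
Product: 3 (4-O-TBS-2,3-O-isopropylidene-L-threose)
Conditions: (COCl)2, DMSO, CH2Cl2, –78 °C; then Et3N, –78 → 0 °C (used crude)
Reagents that add atoms: none
Why: Swern oxidation of the only free primary alcohol gives the α-alkoxy aldehyde. The trans-dioxolane is the stable configuration, so the α-center does not scramble.

**Step 3**
Reactants: 4 (8-bromooctan-1-ol)
Product: 5 (8-bromooctanal)
Conditions: PCC, NaOAc, CH2Cl2, rt
Reagents that add atoms: none
Why: Standard oxidation of a primary alcohol to an aldehyde; the alkyl bromide is unaffected.

**Step 4**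
Reactants: 5; 6 (nonyltriphenylphosphonium bromide)
Product: 7 ((Z)-1-bromoheptadec-8-ene)
Conditions: 6, NaHMDS, THF, 0 °C; then 5, –78 °C → rt
Reagents that add atoms: none (the nonyl unit comes from 6)
Why: Salt-free Wittig reaction of a non-stabilised ylide with an unbranched aldehyde gives the (Z)-alkene with high selectivity (about 95:5).

**Step 5**
Reactants: 7
Product: 8 ((Z)-heptadec-8-enylmagnesium bromide)
Conditions: Mg turnings, I2 (cat.), THF, 40 °C
Reagents that add atoms: Mg, [Mg]
Why: Ordinary Grignard formation from a primary bromide; the isolated Z-alkene is inert.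

**Step 6**
Reactants: 3; 8
Product: 9 (secondary alcohol, TBS ether; carbinol epimer mixture)
Conditions: 8 (1.5 equiv), THF, –78 → 0 °C; aq. NH4Cl
Reagents that add atoms: none (the R group comes from 8)
Why: Grignard 1,2-addition to an aldehyde. The new carbinol center is stereochemically irrelevant because it is oxidised at Step 11; the threitol centers are untouched.

**Step 7**
Reactants: 9
Product: 10 (primary/secondary diol, acetonide retained)
Conditions: TBAF, THF, 0 °C → rt
Reagents that add atoms: none
Why: Fluoride cleavage of the primary silyl ether; the acetonide, Z-alkene and carbinol are stable.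

**Step 8**
Reactants: 10
Product: 11 (α-alkoxy aldehyde with free secondary carbinol; used crude)
Conditions: TEMPO (10 mol %), PhI(OAc)2 (1.1 equiv), CH2Cl2, 0 °C → rt
Reagents that add atoms: none
Why: TEMPO/BAIB oxidation is selective for the unhindered primary alcohol over the hindered secondary one.

**Step 9**
Reactants: 11
Product: 12 (methyl (Z)-enoate, free secondary carbinol)
Conditions: (CF3CH2O)2P(O)CH2CO2Me (1.5 equiv), KHMDS (3.3 equiv), 18-crown-6, THF, –78 °C, then 11
Reagents that add atoms: methyl bis(2,2,2-trifluoroethyl)phosphonoacetate, COC(=O)CP(=O)(OCC(F)(F)F)OCC(F)(F)F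
Why: Still–Gennari Z-selective Horner–Wadsworth–Emmons olefination sets the C2=C3 (Z) geometry needed for six-membered ring closure. The trans-acetonide keeps T4 and T5 configured and disfavors oxa-Michael/lactol closure; extra base covers the free OH.

**Step 10**
Reactants: 12
Product: 13 ((Z)-allylic alcohol/secondary alcohol diol)
Conditions: DIBAL-H (4 equiv), CH2Cl2, –78 → 0 °C
Reagents that add atoms: none (hydride only)
Why: DIBAL reduces the ester to the allylic alcohol, leaving the alkenes and acetonide intact.

**Step 11**
Reactants: 13
Product: 14 ((Z)-enal with T6 ketone)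
Conditions: Dess–Martin periodinane (3 equiv), NaHCO3, CH2Cl2, 0 °C → rt; rapid filtration through silica
Reagents that add atoms: none
Why: DMP oxidises the primary allylic alcohol and the secondary alcohol in one pot, without epimerising the α-stereocenter. This destroys the transient carbinol center of Step 6 and converges the epimer mixture.

**Step 12**
Reactants: 14
Product: 15 (cyclohexenone acetonide, 4,5-O-isopropylidene-protected 16)
Conditions: N-C6F5 pyrrolo[2,1-c][1,2,4]triazolium BF4 (achiral, 20 mol %), DIPEA (20 mol %), THF (0.01 M), 23 → 40 °C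
Reagents that add atoms: none (isomerisation)
Why: Proposed new method: an NHC adds to the Z-enal to give a Breslow intermediate. Its C1 (acyl-anion character, favoured by the electron-poor N-C6F5 carbene) attacks the α-alkoxy dialkyl ketone in a half-chair, cyclohexene-like ring closure. Homoenolate attack at the β-carbon would give a cyclobutane, so it is unproductive. With the trans-acetonide oxygens pseudo-diequatorial, the ketone R group sits equatorial and its oxygen axial, and C1 attacks anti to the C5–O bond (Felkin–Anh). This gives the C6-OH cis to the C5-OH and fixes C6 as (R). Loss of the catalyst then delivers the conjugated enone directly. The closest known reaction type is intramolecular aldehyde–ketone crossed benzoin of saturated keto-aldehydes. It is applied here to a Z-γ-alkoxy enal to build a cyclohex-2-enone and a tertiary α-ketol stereocenter in one step.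

**Step 13**
Reactants: 15
Product: 16 (Pleiogenone A)
Conditions: 80% aq. AcOH, 40 °C, 4 h
Reagents that add atoms: none (water and AcOH are the hydrolysis medium; acetone is lost)
Why: Acid-catalysed acetonide hydrolysis (the strained trans-acetonide is labile) releases the C4/C5 diol without touching the enone or the Z-alkene.

---

**Compound list**
1 | 2,3-O-isopropylidene-L-threitol | OC[C@@H]1OC(C)(C)O[C@H]1CO | starting material
2 | 1-O-TBS-2,3-O-isopropylidene-L-threitol | CC(C)(C)[Si](C)(C)OC[C@@H]1OC(C)(C)O[C@H]1CO | intermediate
3 | 4-O-TBS-2,3-O-isopropylidene-L-threose | CC(C)(C)[Si](C)(C)OC[C@@H]1OC(C)(C)O[C@H]1C=O | intermediate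
4 | 8-bromooctan-1-ol | OCCCCCCCCBr | starting material
5 | 8-bromooctanal | O=CCCCCCCCBr | intermediate
6 | nonyltriphenylphosphonium bromide | CCCCCCCCC[P+](c1ccccc1)(c1ccccc1)c1ccccc1.[Br-] | starting material
7 | (Z)-1-bromoheptadec-8-ene | BrCCCCCCC/C=C\CCCCCCCC | intermediate
8 | (Z)-heptadec-8-enylmagnesium bromide | Br[Mg]CCCCCCC/C=C\CCCCCCCC | intermediate
9 | Grignard adduct, TBS ether (carbinol epimer mixture, drawn unspecified) | CC(C)(C)[Si](C)(C)OC[C@@H]1OC(C)(C)O[C@H]1C(O)CCCCCCC/C=C\CCCCCCCC | intermediate
10 | diol after TBS removal | OC[C@@H]1OC(C)(C)O[C@H]1C(O)CCCCCCC/C=C\CCCCCCCC | intermediate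
11 | hydroxy aldehyde | O=C[C@@H]1OC(C)(C)O[C@H]1C(O)CCCCCCC/C=C\CCCCCCCC | intermediate
12 | methyl (Z)-enoate | COC(=O)/C=C\[C@@H]1OC(C)(C)O[C@H]1C(O)CCCCCCC/C=C\CCCCCCCC | intermediate
13 | (Z)-allylic alcohol/secondary alcohol diol | OC/C=C\[C@@H]1OC(C)(C)O[C@H]1C(O)CCCCCCC/C=C\CCCCCCCC | intermediate
14 | (Z)-enal ketone | O=C/C=C\[C@@H]1OC(C)(C)O[C@H]1C(=O)CCCCCCC/C=C\CCCCCCCC | intermediate
15 | cyclohexenone 4,5-acetonide | CCCCCCCC/C=C\CCCCCCC[C@]1(O)C(=O)C=C[C@@H]2OC(C)(C)O[C@@H]12 | intermediate
16 | Pleiogenone A, (4S,5R,6R)-6-[(Z)-heptadec-8-enyl]-4,5,6-trihydroxycyclohex-2-en-1-one | CCCCCCCC/C=C\CCCCCCC[C@]1(O)C(=O)C=C[C@H](O)[C@H]1O | target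

**Total steps:** 13. **Longest linear sequence:** 11 steps (8-bromooctan-1-ol → 5 → 7 → 8 → 9 → 10 → 11 → 12 → 13 → 14 → 15 → 16); 10 steps from L-threitol acetonide.

**Three steps most likely to fail**
1. **Step 12 (proposed NHC benzoin).** Risks are γ-elimination from the Breslow intermediate, strain from the trans-acetonide, wrong C6 epimer or a retro-benzoin equilibrium. Fallback (known chemistry): reduce enoate 12 with Mg/MeOH, which leaves the Z-alkene in R intact. Then run DIBAL and a double DMP oxidation to the saturated keto-aldehyde. Cyclise it with a thiazolium/DBU intramolecular crossed benzoin to the cyclohexanone, dehydrogenate with IBX to the enone, and hydrolyse the acetonide as in Step 13.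
2. **Step 9 (Still–Gennari on hydroxy-aldehyde 11).** Risks are β-elimination, epimerisation or oxa-Michael reaction of the free alkoxide, and lower Z-selectivity. Fallback: TES-protect the carbinol of 11, then Ohira–Bestmann homologation to the terminal alkyne. Acylate with n-BuLi/ClCO2Me to the ynoate, reduce with Zn(Cu/Ag) to the Z-enoate, and remove the TES to reach 12.
3. **Step 11 (one-pot double oxidation to the Z-keto-enal).** Risks are Z→E isomerisation or decomposition of the sensitive enal. Fallback: TBS-protect the primary allylic OH of 13, oxidise only the secondary alcohol with DMP, remove the TBS with HF·pyridine, and make the Z-enal by MnO2 oxidation immediately before Step 12.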